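Monday's flask was stopped at 2.0 min, the end of the feed, earlier than Tuesday's at 6.0 min, and your quick hunch was that Tuesday's therefore ends with the longer chains, so I reckoned it through.

| setting | eta | beta | zeta | Tuesday's | Monday's |
|---|---|---|---|---|---|
| free monomer | 5.0 × 10⁻⁴ M (fed, over 2.0 min) | 7.5 × 10⁻⁴ M (fed, over 2.0 min) | 0.0010 M (fed, over 2.0 min) | 0.0010 M (fed, over 2.0 min) | 0.0010 M (fed, over 2.0 min) |
| transfer agent | 0.10 mM | 0.10 mM | 0.050 mM | 0.100 mM | 0.100 mM |
| initiator | 0.76 mol% | 0.76 mol% | 0.76 mol% | 0.76 mol% | 0.76 mol% |
| remark | run made earlier; the fed solution adds 0.50 times the starting volume | run made earlier; the fed solution adds 0.50 times the starting volume | run made earlier; the fed solution adds 0.50 times the starting volume | the fed solution adds 0.50 times the starting volume | the fed solution adds 0.50 times the starting volume |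
| time |  |  |  | 6.0 min | 2.0 min |

| run | time / min | monomer in chains / % |
|---|---|---|
| eta | 0.500 | 0.9 |
| eta | 0.833 | 2.8 |
| eta | 1.50 | 7.8 |
| eta | 3.00 | 17.5 |
| eta | 6.00 | 25.8 |
| beta | 0.500 | 1.7 |
| beta | 1.50 | 11.6 |
| beta | 3.00 | 23.8 |
| beta | 4.00 | 29.8 |
| beta | 6.00 | 33.3 |
| zeta | 0.500 | 3.0 |
| zeta | 0.833 | 8.0 |
| zeta | 1.50 | 17.4 |
| zeta | 3.00 | 42.7 |
| zeta | 6.00 | 63.5 |

(readings scatter by 1 percentage point)

- charges are per starting volume, the dose included; the dosed solution carries all of it
- the average divides the monomer in chains by the number of chains begun, living and dead together
- the earlier runs do not show the number of chains; that part of a forecast is a guess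
- percentages count the whole charge, also what has not yet gone in

* which of the two ends with the longer chains by the average number of monomer units in a chain (chains begun, living or dead) ("neither" if they lie within 10%) (Tuesday's / Monday's / neither)
* average number of monomer units in a chain (chains begun, living or dead) at the end, Tuesday's
* average number of monomer units in a chain (chains begun, living or dead) at the end, Monday's

The runs do not show the number of chains, so I made a guess: each part of initiator charged has begun one chain by the end of the feed, and the transfer agent begins none. The average length is then the fraction of the charge in chains times one over the loading. One over 0.76 mol% gives 132, the full-uptake length, meaning the units per chain begun if the whole charge of free monomer went into chains. Both flasks share it, so the comparison rests on their fractions. The eta and beta runs hold equal transfer agent and differ by 0.250 mM of charge, and these two flasks lie that same step above beta, so I extended the readings in a straight line. Monday's time lies a third of the way between the readings at 1.50 min and 3.00 min: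

at 6.00 min: 40.8% in chains, so 53.7 units for Tuesday's

at 1.50 min and 3.00 min: 15.4% and 30.1%

at 2.0 min: 20.3% in chains, so 26.7 units for Monday's

The forecast also named Tuesday's, but gave 45 and 23. It started from 58 and 27, and then, in its words, “Transfer-begun chains would lower both, so I shade them down”. There I differed, since I did not shade.

The flasks gave 55.4 for Tuesday's and 29.1 for Monday's, so Tuesday's ended longer.

    free monomer + initiator → living end + monomer in chains (k = 426 L mol⁻¹ s⁻¹)
    free monomer + living end → monomer in chains + living end, rate k2*[living end]*[free monomer] (k = 1390 L mol⁻¹ s⁻¹)
    living end + transfer agent → dead chain (kL = 127 L mol⁻¹ s⁻¹)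

Tuesday's held 42.1% of its charge in chains and Monday's 22.1%, and times 132 these make 55.6 and 29.2. The flask like Tuesday's but with 1.3 mol% of initiator has a full-uptake length of 76.9, shorter than Tuesday's 132. At 6.00 min it held 61.1% in chains with 0% of its initiator left, and the product is 47.0. Its length came out at 47.0.

The earlier runs and the new flask stem from a simulated flask with constants of no real substance.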